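## Structural features

The target is a 3,3''-linked biflavonoid: C3 of a 5,7,4'-trihydroxyflavanone is bonded directly to C3 of a 5,7,4'-trihydroxyflavone. The flavanone consists of the phloroglucinol-type ring A, the pyranone ring C (O1, C2, C3, C4, C4a, C8a) and a 4-hydroxyphenyl ring B on C2; the flavone half is flat and has no stereocentre. The only stereocentres are the neighbouring C2 (S) and C3 (R) of the flavanone, and the 2-aryl and 3-flavonyl groups are trans, which is the diequatorial and thermodynamically preferred arrangement. Both centres become fragile once the C4 ketone is present: C3–H is enolisable, and the C2–O1 bond can open by retro-oxa-Michael reaction to a chalcone, most easily under base, which would erase both centres. Six phenols, two of them chelated to carbonyl groups, call for protection that comes off without base. The real difficulty is to make the crowded sp3–sp2 bond C3–C3'', flanked by the flavone carbonyl and its 2-aryl group, together with the absolute configuration at C2 and C3. The key step reads ring C as a heterodiene O1=C8a–C4a=C4 (an ortho-quinone methide of ring A) plus the two-carbon unit C2–C3, an E alkene that already carries ring B on C2 and the flavone on C3.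

## Logic of the disconnections

16 from 15. Six O–C bonds are cut: five methoxymethyl acetals and one aryl acetate. All six fall in one acid-catalysed methanolysis, so no base touches the finished flavanone. The forward step must be acidic and short enough to leave C2 and C3 alone.

15 from 13 through 14. The C4 carbonyl is taken back to a CH2 group. Without the ketone, C3 is not enolisable and C2–O1 is an ordinary benzylic aryl ether, so the stereocentres can be made and carried safely. The forward step must oxidise C4–H selectively. Ring A therefore keeps electron-donating ether groups, which make C4–H the best hydride donor. Ring B carries an electron-poor acetate so that C2–H is not attacked; this is why 13 is cut to 12 at the acetyl C–O bond.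

12 from 7 and 10 through 11. O1–C2 and C3–C4 are cut. This removes ring C and both stereocentres in one move and leaves two achiral pieces of similar size. The forward step must control alkene face, regiochemistry and the trans relationship. The precursors are designed for this. 7 has exactly one free phenol, the one the catalyst must bind and the one that makes the alkene carbon next to the flavone nucleophilic; all other phenols are acetals. 10 keeps its phenol free and has two alkoxy donors that make ionisation of the primary benzylic alcohol easy. The same donors make 10 prone to self-alkylation, so it is made fresh and added slowly.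

10 from 9 from 8. A C–H bond (aldehyde reduction) and two acetal C–O bonds are cut. The chelated ortho hydroxyl of 8 stays free during protection, so the pattern needed for 11 comes without extra steps.

7 from 4 and 5 through 6. The bond between flavone C3 and the alkene carbon is cut (vinyl–vinyl C–C, Heck transform), then the acetate of 6. 5 brings ring B with its phenol masked as the only base-labile group in the molecule, so it is unmasked selectively in the same flask. A longer route through a 3-methylflavone, radical bromination, a phosphonate and an olefination was set aside. Bromine radicals and HBr beside three acetals and two electron-rich rings are one weak point, and olefination of a phenolate-bearing aldehyde is another.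

4 from 2 from 1. The C3–I bond and three acetal C–O bonds are cut. The whole flavone half is then a commercial natural product. The forward step must metalate C3–H rather than the ring positions next to the acetals.

## Other disconnections considered

Alternative 1: The cut is flavanone C2–C3. In the forward direction the diazo ketone A1 has the diazo carbon bearing the flavon-3-yl group and a 4-(methoxymethoxy)benzyl ether on the future O1. With the appropriate enantiomer of Rh2(PTTL)4 (dirhodium tetrakis[N-phthaloyl-tert-leucinate], divalent rhodium) it would give a donor/acceptor carbenoid that inserts into one enantiotopic benzylic C–H bond and closes ring C to A2.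
- In its favour: C4 is a ketone from the start, so no late C–H oxidation is needed. On this point it is better than the chosen plan, which spends steps 8 and 9. It also needs no acid and no free phenol.
- Equal: both plans set C2 and C3 in one catalytic step.
- Against: the insertion closes a six-membered ring, less favoured than the five-membered closures that dominate this chemistry. The ether oxygen sits where it can form an oxonium ylide and shift the benzyl group to carbon, giving a benzofuranone. The carbenoid is wedged between a di-ortho-substituted aryl ketone and the flavone. The kinetic product may be cis, which would need epimerisation at C3 under conditions that threaten ring opening.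
- Step economy: A1 requires a deoxybenzoin-type ketone and a diazo transfer, so the two steps saved late are more than spent early.
- Mechanism: the chosen cycloaddition rests on closer precedent than enantiotopic C–H selection at this crowded site.

Alternative 2: The cut is C4a–C5 and C8–C8a, so ring A is grown last. The enantiopure 5-bromodihydropyranone A3 would react with 1-methoxy-1,3-bis(trimethylsilyloxy)buta-1,3-diene A4. Loss of HBr, methanol and the silyl groups would aromatise the adduct to A5.
- In its favour: ring A appears with free 5,7-hydroxyls and the ketone in place. It is better than the chosen plan in protecting-group and oxidation-state economy on that ring.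
- Against: A3 is a vinylogous ester and a weak dienophile. C2 (β-alkoxy ketone) and C3 (α to the ketone) must survive Lewis acid, heat and released HBr, which is a higher risk to configuration than in the chosen plan, where the ketone arrives last under neutral conditions. The acetals elsewhere are also exposed to HBr.
- Structure: the hard problem, joining C3 to the flavone with control of two centres, is only moved into the preparation of A3.
- Step economy: the linear sequence to A3 is long, so it is worse overall.

Alternative 3: The cut is flavone C3–C4 and O1–C2, so the flavone ring is built in place. Aldehyde 9 and the 3-(arylethynyl)flavan A6 would react under [Cp*RhCl2]2 (trivalent rhodium), AgSbF6 and Cu(OAc)2 by phenol-directed aldehyde C–H activation, alkyne insertion and C–O bond formation to give A7.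
- In its favour: it is convergent and reuses 9. The key step needs no acid, so it tolerates acetals better than the chosen step.
- Equal: A7 is the all-acetal counterpart of 13, so the endgame (C4 oxidation, deprotection) would be the same.
- Against: both stereocentres must already exist in A6. Making an enantiopure 2,3-trans-3-alkynylflavan is a problem of the same kind and size as the one the chosen key step solves, so an asymmetric step is added, not avoided. Insertion regiochemistry for an alkyne with one aryl and one bulky secondary alkyl end is uncertain. Hot Cu(OAc)2 meets an electron-rich flavan with two benzylic positions.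
- Step economy: the flavone, which the chosen plan buys as 1, is rebuilt atom by atom, so it is worse.

Key step: step 6

Assumption: which antipode of TRIP leads to the 2S,3R series cannot be deduced with certainty from a model. The enantiomer of the catalyst is chosen by a test run so that 12 is formed.

## Route

Step 1
Reactants: 1 apigenin [5,7-dihydroxy-2-(4-hydroxyphenyl)-4H-chromen-4-one]
Product: 2 5,7-bis(methoxymethoxy)-2-[4-(methoxymethoxy)phenyl]-4H-chromen-4-one
Conditions: NaH, MOMCl, DMF, 0 °C → rt
Reagents that add atoms: chloromethyl methyl ether (MOMCl), COCCl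
Why: Williamson-type O-alkylation; NaH in DMF is strong enough to break the chelate of the 5-hydroxyl to the carbonyl, so all three phenols should be capped.

Step 2
Reactants: 2 5,7-bis(methoxymethoxy)-2-[4-(methoxymethoxy)phenyl]-4H-chromen-4-one
Product: 4 3-iodo-5,7-bis(methoxymethoxy)-2-[4-(methoxymethoxy)phenyl]-4H-chromen-4-one, via 3-lithioflavone 3 (not isolated)
Conditions: LiN(iPr)2 (LDA), THF, −78 °C; then I2, THF, −78 °C → 0 °C
Reagents that add atoms: iodine, II
Why: Carbonyl-directed deprotonation of the vinylic C3–H of a flavone by a lithium amide, then iodinolysis of the C–Li bond, is established chemistry. The hindered amide should be too weak to metalate aryl C–H next to the acetals at −78 °C, and the cold quench avoids ring opening of 3.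

Step 3
Reactants: 4 3-iodo-5,7-bis(methoxymethoxy)-2-[4-(methoxymethoxy)phenyl]-4H-chromen-4-one; 5 4-acetoxystyrene (4-ethenylphenyl acetate)
Product: 7 3-[(E)-2-(4-hydroxyphenyl)ethenyl]-5,7-bis(methoxymethoxy)-2-[4-(methoxymethoxy)phenyl]-4H-chromen-4-one, via styrylflavone acetate 6 (not isolated)
Conditions: Pd(OAc)2 (5 mol%), Bu4NBr, NaHCO3, DMF, 90 °C; then MeOH, K2CO3 (cat.), rt
Reagents that add atoms: none
Why: Mizoroki–Heck reaction under ligand-free phase-transfer conditions: Pd(OAc)2 (divalent palladium) is reduced in situ to zerovalent palladium, which adds to the C3–I bond; syn insertion at the terminal alkene carbon and syn β-hydride elimination give the E styrene. Carbonate-catalysed transesterification with methanol then frees the one phenol, and the acetals are inert to it.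

Step 4
Reactants: 8 2,4,6-trihydroxybenzaldehyde
Product: 9 2-hydroxy-4,6-bis(methoxymethoxy)benzaldehyde
Conditions: MOMCl (2.2 equiv), iPr2NEt, CH2Cl2, 0 °C
Reagents that add atoms: chloromethyl methyl ether (MOMCl), COCCl
Why: Selective O-alkylation; after the 4-hydroxyl and one ortho hydroxyl are capped, the remaining ortho hydroxyl is locked in a hydrogen bond to the aldehyde and should stay free under a mild amine base.

Step 5
Reactants: 9 2-hydroxy-4,6-bis(methoxymethoxy)benzaldehyde
Product: 10 2-(hydroxymethyl)-3,5-bis(methoxymethoxy)phenol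
Conditions: NaBH4, THF/EtOH, 0 °C; pH 7 buffer work-up; used at once
Reagents that add atoms: none
Why: Borohydride reduction of an aldehyde; low temperature and neutral work-up are chosen because this very electron-rich benzylic alcohol ionises easily, and it is not stored.

Step 6
Reactants: 7 3-[(E)-2-(4-hydroxyphenyl)ethenyl]-5,7-bis(methoxymethoxy)-2-[4-(methoxymethoxy)phenyl]-4H-chromen-4-one; 10 2-(hydroxymethyl)-3,5-bis(methoxymethoxy)phenol
Product: 12 3-[(2S,3R)-2-(4-hydroxyphenyl)-5,7-bis(methoxymethoxy)-3,4-dihydro-2H-chromen-3-yl]-5,7-bis(methoxymethoxy)-2-[4-(methoxymethoxy)phenyl]-4H-chromen-4-one, via ortho-quinone methide 11 (not isolated)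
Conditions: TRIP [3,3'-bis(2,4,6-triisopropylphenyl)-1,1'-binaphthyl-2,2'-diyl hydrogen phosphate] (10 mol%, using the enantiomer that gives 2S,3R), 4 Å MS, toluene/CH2Cl2, −20 °C; 10 (1.5 equiv) added slowly by syringe pump
Reagents that add atoms: none
Why: The phosphoric acid should ionise the benzylic alcohol of 10, made easy by the 3- and 5-alkoxy donors, to the ortho-quinone methide 11, which stays hydrogen-bonded to the P–OH group while the phosphoryl oxygen binds the single free phenol of 7. The alkene carbon that bears the flavone, made nucleophilic by the para-hydroxyl push, attacks the exocyclic CH2 of 11 (C3–C4), and the para-quinone-methide-like benzylic carbon is then captured by the ring A oxygen (O1–C2), an asynchronous inverse-electron-demand oxa-[4+2] cycloaddition. The closest known reaction type is the chiral phosphoric acid catalysed [4+2] cycloaddition of ortho-quinone methides generated in situ from 2-hydroxybenzyl alcohols with hydroxystyrenes to give 2-arylchromans. The dihydropyran ring closes in cycloaddition mode (O1, C8a, C4a, C4 from 11 and C2, C3 from the alkene), which in the stepwise limit is a 6-exo-trig attack of the phenolate oxygen on the quinone methide carbon. C3 is set in the C–C bond-forming event by the alkene face that the chiral phosphate pocket leaves open, and C2 follows from suprafacial addition to the E alkene, so the 2,3-trans pair should result; were the closure stepwise, the diequatorial trans isomer is also the thermodynamic one. Regiochemistry is secured by the 4-hydroxyphenyl donor, which places the positive charge on the future C2. The step also needs chemoselectivity against Friedel–Crafts alkylation of the electron-rich rings by 11 and survival of the acetals, which slow addition of 10, low temperature, a weak acid and dry conditions should provide.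

Step 7
Reactants: 12 3-[(2S,3R)-2-(4-hydroxyphenyl)-5,7-bis(methoxymethoxy)-3,4-dihydro-2H-chromen-3-yl]-5,7-bis(methoxymethoxy)-2-[4-(methoxymethoxy)phenyl]-4H-chromen-4-one
Product: 13 4-[(2S,3R)-3-{5,7-bis(methoxymethoxy)-2-[4-(methoxymethoxy)phenyl]-4-oxo-4H-chromen-3-yl}-5,7-bis(methoxymethoxy)-3,4-dihydro-2H-chromen-2-yl]phenyl acetate
Conditions: Ac2O, pyridine, DMAP (cat.), CH2Cl2, 0 °C → rt
Reagents that add atoms: acetic anhydride, CC(=O)OC(C)=O
Why: DMAP-catalysed O-acylation of the only free phenol; the acetate makes ring B electron-poor, so C2–H is a poor hydride donor in step 8, and it later leaves in the same acid methanolysis as the acetals.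

Step 8
Reactants: 13 4-[(2S,3R)-3-{5,7-bis(methoxymethoxy)-2-[4-(methoxymethoxy)phenyl]-4-oxo-4H-chromen-3-yl}-5,7-bis(methoxymethoxy)-3,4-dihydro-2H-chromen-2-yl]phenyl acetate
Product: 14 4-[(2S,3S,4RS)-3-{5,7-bis(methoxymethoxy)-2-[4-(methoxymethoxy)phenyl]-4-oxo-4H-chromen-3-yl}-4-hydroxy-5,7-bis(methoxymethoxy)-3,4-dihydro-2H-chromen-2-yl]phenyl acetate (C4 epimers; C2 and C3 spatially unchanged, the C3 descriptor changes only through the priority rules)
Conditions: DDQ (2 equiv), CH2Cl2/H2O (18:1), 0 °C → rt
Reagents that add atoms: water, O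
Why: Benzylic C–H oxidation by hydride abstraction with DDQ: C4–H, activated by the 5- and 7-alkoxy groups and O1 of ring A, gives a quinone-methide-type cation that water traps, a reaction established on 5,7-dialkoxyflavan derivatives. C2 and C3 are not involved, and the C4 configuration is irrelevant because the next step removes it.

Step 9
Reactants: 14 4-[(2S,3S,4RS)-3-{5,7-bis(methoxymethoxy)-2-[4-(methoxymethoxy)phenyl]-4-oxo-4H-chromen-3-yl}-4-hydroxy-5,7-bis(methoxymethoxy)-3,4-dihydro-2H-chromen-2-yl]phenyl acetate
Product: 15 4-[(2S,3R)-3-{5,7-bis(methoxymethoxy)-2-[4-(methoxymethoxy)phenyl]-4-oxo-4H-chromen-3-yl}-5,7-bis(methoxymethoxy)-4-oxo-3,4-dihydro-2H-chromen-2-yl]phenyl acetate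
Conditions: Dess–Martin periodinane, pyridine, CH2Cl2, 0 °C → rt
Reagents that add atoms: none
Why: Dess–Martin oxidation of a secondary benzylic alcohol under buffered, near-neutral conditions, so the C3–H now α to the ketone should not epimerise and ring C should not open; both C4 epimers converge on one ketone.

Step 10
Reactants: 15 4-[(2S,3R)-3-{5,7-bis(methoxymethoxy)-2-[4-(methoxymethoxy)phenyl]-4-oxo-4H-chromen-3-yl}-5,7-bis(methoxymethoxy)-4-oxo-3,4-dihydro-2H-chromen-2-yl]phenyl acetate
Product: 16 (2S,3R)-3-[5,7-dihydroxy-2-(4-hydroxyphenyl)-4-oxo-4H-chromen-3-yl]-5,7-dihydroxy-2-(4-hydroxyphenyl)-2,3-dihydro-4H-chromen-4-one (CNP0208264.1)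
Conditions: HCl (3 M) in MeOH/THF, 45 °C; stopped at full conversion
Reagents that add atoms: none
Why: Acid-catalysed acetal cleavage of five methoxymethyl ethers and acid-catalysed transesterification of the aryl acetate in methanol. Acid, not base, keeps the C2–O1 bond closed, and the 2,3-trans arrangement is also the thermodynamic one, so both centres should be retained.

## Compound list

1 | apigenin, 5,7-dihydroxy-2-(4-hydroxyphenyl)-4H-chromen-4-one | O=c1cc(-c2ccc(O)cc2)oc2cc(O)cc(O)c12 | starting material
2 | 5,7-bis(methoxymethoxy)-2-[4-(methoxymethoxy)phenyl]-4H-chromen-4-one | O=c1cc(-c2ccc(OCOC)cc2)oc2cc(OCOC)cc(OCOC)c12 | intermediate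
3 | 3-lithio-5,7-bis(methoxymethoxy)-2-[4-(methoxymethoxy)phenyl]-4H-chromen-4-one (not isolated) | [Li]c1c(-c2ccc(OCOC)cc2)oc2cc(OCOC)cc(OCOC)c2c1=O | intermediate
4 | 3-iodo-5,7-bis(methoxymethoxy)-2-[4-(methoxymethoxy)phenyl]-4H-chromen-4-one | Ic1c(-c2ccc(OCOC)cc2)oc2cc(OCOC)cc(OCOC)c2c1=O | intermediate
5 | 4-acetoxystyrene, 4-ethenylphenyl acetate | C=Cc1ccc(OC(C)=O)cc1 | starting material
6 | 4-[(E)-2-{5,7-bis(methoxymethoxy)-2-[4-(methoxymethoxy)phenyl]-4-oxo-4H-chromen-3-yl}ethenyl]phenyl acetate (not isolated) | CC(=O)Oc1ccc(/C=C/c2c(-c3ccc(OCOC)cc3)oc3cc(OCOC)cc(OCOC)c3c2=O)cc1 | intermediate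
7 | 3-[(E)-2-(4-hydroxyphenyl)ethenyl]-5,7-bis(methoxymethoxy)-2-[4-(methoxymethoxy)phenyl]-4H-chromen-4-one | Oc1ccc(/C=C/c2c(-c3ccc(OCOC)cc3)oc3cc(OCOC)cc(OCOC)c3c2=O)cc1 | intermediate
8 | 2,4,6-trihydroxybenzaldehyde | O=Cc1c(O)cc(O)cc1O | starting material
9 | 2-hydroxy-4,6-bis(methoxymethoxy)benzaldehyde | O=Cc1c(O)cc(OCOC)cc1OCOC | intermediate
10 | 2-(hydroxymethyl)-3,5-bis(methoxymethoxy)phenol | OCc1c(O)cc(OCOC)cc1OCOC | intermediate
11 | 3,5-bis(methoxymethoxy)-6-methylidenecyclohexa-2,4-dien-1-one (ortho-quinone methide, not isolated) | C=C1C(=O)C=C(OCOC)C=C1OCOC | intermediate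
12 | 3-[(2S,3R)-2-(4-hydroxyphenyl)-5,7-bis(methoxymethoxy)-3,4-dihydro-2H-chromen-3-yl]-5,7-bis(methoxymethoxy)-2-[4-(methoxymethoxy)phenyl]-4H-chromen-4-one | C1c2c(OCOC)cc(OCOC)cc2O[C@H](c2ccc(O)cc2)[C@H]1c1c(-c2ccc(OCOC)cc2)oc2cc(OCOC)cc(OCOC)c2c1=O | intermediate
13 | 4-[(2S,3R)-3-{5,7-bis(methoxymethoxy)-2-[4-(methoxymethoxy)phenyl]-4-oxo-4H-chromen-3-yl}-5,7-bis(methoxymethoxy)-3,4-dihydro-2H-chromen-2-yl]phenyl acetate | C1c2c(OCOC)cc(OCOC)cc2O[C@H](c2ccc(OC(C)=O)cc2)[C@H]1c1c(-c2ccc(OCOC)cc2)oc2cc(OCOC)cc(OCOC)c2c1=O | intermediate
14 | 4-[(2S,3S,4RS)-3-{5,7-bis(methoxymethoxy)-2-[4-(methoxymethoxy)phenyl]-4-oxo-4H-chromen-3-yl}-4-hydroxy-5,7-bis(methoxymethoxy)-3,4-dihydro-2H-chromen-2-yl]phenyl acetate (C4 epimers) | OC1c2c(OCOC)cc(OCOC)cc2O[C@H](c2ccc(OC(C)=O)cc2)[C@H]1c1c(-c2ccc(OCOC)cc2)oc2cc(OCOC)cc(OCOC)c2c1=O | intermediate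
15 | 4-[(2S,3R)-3-{5,7-bis(methoxymethoxy)-2-[4-(methoxymethoxy)phenyl]-4-oxo-4H-chromen-3-yl}-5,7-bis(methoxymethoxy)-4-oxo-3,4-dihydro-2H-chromen-2-yl]phenyl acetate | O=C1c2c(OCOC)cc(OCOC)cc2O[C@H](c2ccc(OC(C)=O)cc2)[C@H]1c1c(-c2ccc(OCOC)cc2)oc2cc(OCOC)cc(OCOC)c2c1=O | intermediate
16 | (2S,3R)-3-[5,7-dihydroxy-2-(4-hydroxyphenyl)-4-oxo-4H-chromen-3-yl]-5,7-dihydroxy-2-(4-hydroxyphenyl)-2,3-dihydro-4H-chromen-4-one | O=C1c2c(O)cc(O)cc2O[C@H](c2ccc(O)cc2)[C@H]1c1c(-c2ccc(O)cc2)oc2cc(O)cc(O)c2c1=O | target

## Step count and least certain steps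

Total: 10 steps. Longest linear sequence: 8 steps (1, 2, 3, 6, 7, 8, 9, 10); steps 4 and 5 form the second branch.

Step 6 (key step). The most likely failure is poor enantiofacial discrimination. The methide carbon of 11 is unsubstituted and gives the catalyst little to hold, and the alkene carries a bulky flavone outside the usual substrate range. Friedel–Crafts alkylation of electron-rich rings by 11 may also compete with the cycloaddition. The fallback sets out from 7 and 10 and comes back at 12. The cycloaddition is run with the achiral acid diphenyl hydrogen phosphate, where acid strength, temperature and stoichiometry can be tuned for chemoselectivity alone. This should give 12 together with its (2R,3S) enantiomer F1. The mixture is acylated with (1S)-camphanic chloride (Et3N, DMAP, CH2Cl2) to two diastereomeric esters, the camphanate of 12 F2 and the camphanate of the enantiomer F3. These are separated by chromatography or crystallisation, and K2CO3 in MeOH at room temperature cleaves F2 to 12; the ketone-free chroman is stable to this mild base.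

Step 2. Deprotonation may stray to ring positions flanked by the acetals, or 3 may ring-open to an ynone phenolate before the quench, giving regioisomeric iodides or decomposition. The fallback sets out from 2 and 5 and comes back at 6, which is methanolysed to 7 as in step 3. It is a direct oxidative (Fujiwara–Moritani) alkenylation of the flavone C3–H with Pd(OAc)2 (divalent palladium), Cu(OAc)2, Ag2CO3 and pivalic acid in DMF at about 100 °C; electrophilic palladation of chromones takes place at C3. No iodide and no new compound are needed.

Step 8. The C4 cation may lose the C3 proton instead of adding water. That would give a flav-3-ene, destroy the C3 stereocentre and open the way to over-oxidation. The fallback sets out from 13 and comes back at 15. DDQ in CH2Cl2/MeOH, a homogeneous medium with a better nucleophile, should trap the cation as the 4-methoxyflavan F4. A second DDQ treatment in wet CH2Cl2 removes the remaining C4–H of this benzylic ether as hydride, and hydrolysis of the oxocarbenium ion gives 15 directly, so 14 and step 9 are bypassed.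

Step 5. The phenolate of the product can expel the benzylic oxygen during reduction or work-up and form 11 early, leading to over-reduction to a methyl group or to self-condensation on concentration. The fallback sets out from 9 and comes back at 10. The phenol is silylated (tBuMe2SiCl, imidazole, DMF) to the silyl ether aldehyde F5, which NaBH4 reduces to the storable silyl ether alcohol F6; with the phenol blocked the quinone methide pathway is closed. Bu4NF buffered with AcOH in THF at −20 °C then releases 10 immediately before step 6.

## Further compounds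

F1 | step 6 | 3-[(2R,3S)-2-(4-hydroxyphenyl)-5,7-bis(methoxymethoxy)-3,4-dihydro-2H-chromen-3-yl]-5,7-bis(methoxymethoxy)-2-[4-(methoxymethoxy)phenyl]-4H-chromen-4-one (enantiomer of 12) | C1c2c(OCOC)cc(OCOC)cc2O[C@@H](c2ccc(O)cc2)[C@@H]1c1c(-c2ccc(OCOC)cc2)oc2cc(OCOC)cc(OCOC)c2c1=O
F2 | step 6 | 4-[(2S,3R)-3-{5,7-bis(methoxymethoxy)-2-[4-(methoxymethoxy)phenyl]-4-oxo-4H-chromen-3-yl}-5,7-bis(methoxymethoxy)-3,4-dihydro-2H-chromen-2-yl]phenyl (1S,4R)-4,7,7-trimethyl-3-oxo-2-oxabicyclo[2.2.1]heptane-1-carboxylate (camphanate of 12) | C1c2c(OCOC)cc(OCOC)cc2O[C@H](c2ccc(OC(=O)[C@@]34CC[C@@](C)(C(=O)O3)C4(C)C)cc2)[C@H]1c1c(-c2ccc(OCOC)cc2)oc2cc(OCOC)cc(OCOC)c2c1=O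
F3 | step 6 | 4-[(2R,3S)-3-{5,7-bis(methoxymethoxy)-2-[4-(methoxymethoxy)phenyl]-4-oxo-4H-chromen-3-yl}-5,7-bis(methoxymethoxy)-3,4-dihydro-2H-chromen-2-yl]phenyl (1S,4R)-4,7,7-trimethyl-3-oxo-2-oxabicyclo[2.2.1]heptane-1-carboxylate (camphanate of F1) | C1c2c(OCOC)cc(OCOC)cc2O[C@@H](c2ccc(OC(=O)[C@@]34CC[C@@](C)(C(=O)O3)C4(C)C)cc2)[C@@H]1c1c(-c2ccc(OCOC)cc2)oc2cc(OCOC)cc(OCOC)c2c1=O
F0 | step 2 | none | none
F4 | step 8 | 4-[(2S,3S,4RS)-3-{5,7-bis(methoxymethoxy)-2-[4-(methoxymethoxy)phenyl]-4-oxo-4H-chromen-3-yl}-4-methoxy-5,7-bis(methoxymethoxy)-3,4-dihydro-2H-chromen-2-yl]phenyl acetate (C4 epimers) | COC1c2c(OCOC)cc(OCOC)cc2O[C@H](c2ccc(OC(C)=O)cc2)[C@H]1c1c(-c2ccc(OCOC)cc2)oc2cc(OCOC)cc(OCOC)c2c1=O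
F5 | step 5 | 2-[(tert-butyldimethylsilyl)oxy]-4,6-bis(methoxymethoxy)benzaldehyde | O=Cc1c(O[Si](C)(C)C(C)(C)C)cc(OCOC)cc1OCOC
F6 | step 5 | {2-[(tert-butyldimethylsilyl)oxy]-4,6-bis(methoxymethoxy)phenyl}methanol | OCc1c(O[Si](C)(C)C(C)(C)C)cc(OCOC)cc1OCOC
A1 | alternative 1 | 2-diazo-1-{2-[(tert-butyldimethylsilyl)oxy]-4-(methoxymethoxy)-6-{[4-(methoxymethoxy)phenyl]methoxy}phenyl}-2-{5,7-bis(methoxymethoxy)-2-[4-(methoxymethoxy)phenyl]-4-oxo-4H-chromen-3-yl}ethan-1-one | [N-]=[N+]=C(C(=O)c1c(O[Si](C)(C)C(C)(C)C)cc(OCOC)cc1OCc1ccc(OCOC)cc1)c1c(-c2ccc(OCOC)cc2)oc2cc(OCOC)cc(OCOC)c2c1=O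
A2 | alternative 1 | (2S,3R)-3-{5,7-bis(methoxymethoxy)-2-[4-(methoxymethoxy)phenyl]-4-oxo-4H-chromen-3-yl}-5-[(tert-butyldimethylsilyl)oxy]-7-(methoxymethoxy)-2-[4-(methoxymethoxy)phenyl]-2,3-dihydro-4H-chromen-4-one | O=C1c2c(O[Si](C)(C)C(C)(C)C)cc(OCOC)cc2O[C@H](c2ccc(OCOC)cc2)[C@H]1c1c(-c2ccc(OCOC)cc2)oc2cc(OCOC)cc(OCOC)c2c1=O
A3 | alternative 2 | (2S,3R)-5-bromo-3-{5,7-bis(methoxymethoxy)-2-[4-(methoxymethoxy)phenyl]-4-oxo-4H-chromen-3-yl}-2-[4-(methoxymethoxy)phenyl]-2,3-dihydro-4H-pyran-4-one | O=C1C(Br)=CO[C@H](c2ccc(OCOC)cc2)[C@H]1c1c(-c2ccc(OCOC)cc2)oc2cc(OCOC)cc(OCOC)c2c1=O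
A4 | alternative 2 | 1-methoxy-1,3-bis(trimethylsilyloxy)buta-1,3-diene | COC(O[Si](C)(C)C)=CC(=C)O[Si](C)(C)C
A5 | alternative 2 | (2S,3R)-3-{5,7-bis(methoxymethoxy)-2-[4-(methoxymethoxy)phenyl]-4-oxo-4H-chromen-3-yl}-5,7-dihydroxy-2-[4-(methoxymethoxy)phenyl]-2,3-dihydro-4H-chromen-4-one | O=C1c2c(O)cc(O)cc2O[C@H](c2ccc(OCOC)cc2)[C@H]1c1c(-c2ccc(OCOC)cc2)oc2cc(OCOC)cc(OCOC)c2c1=O
A6 | alternative 3 | (2S,3R)-5,7-bis(methoxymethoxy)-2-[4-(methoxymethoxy)phenyl]-3-{[4-(methoxymethoxy)phenyl]ethynyl}-3,4-dihydro-2H-chromene | C1c2c(OCOC)cc(OCOC)cc2O[C@H](c2ccc(OCOC)cc2)[C@H]1C#Cc1ccc(OCOC)cc1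
A7 | alternative 3 | 3-[(2S,3R)-5,7-bis(methoxymethoxy)-2-[4-(methoxymethoxy)phenyl]-3,4-dihydro-2H-chromen-3-yl]-5,7-bis(methoxymethoxy)-2-[4-(methoxymethoxy)phenyl]-4H-chromen-4-one | C1c2c(OCOC)cc(OCOC)cc2O[C@H](c2ccc(OCOC)cc2)[C@H]1c1c(-c2ccc(OCOC)cc2)oc2cc(OCOC)cc(OCOC)c2c1=O
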